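**Retrosynthetic overview**
- The target acid comes from a bicyclic hydroxy methyl ester by oxidation of the ring carbinol and O-demethylation.
- Both rings (the cyclohexene and the cyclopentane of the trans-hydrindane) form together in one ester-endo intramolecular Diels–Alder reaction of an acyclic (2E,7E,9E,11E)-tetraenoate; no ring exists before that step.
- The tetraene comes from a benzylphosphonate olefination and two formyl-ylide Wittig homologations; the enoate comes from cross-metathesis with methyl 2-ethylacrylate.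
- The Et/OH/Me triad comes from butanal, formaldehyde and an (E)-crotylboronate: amine-catalysed α-hydroxymethylation (first stereocentre), then phosphoric-acid-catalysed crotylboration.

Assumption: methyl 2-ethylacrylate, 2-(triphenylphosphoranylidene)butanal and the three organocatalysts (either antipode) are taken as purchasable; catalyst antipodes are assigned from the usual facial models and would be confirmed on the first intermediate.

**Step 1**
Reactants: 1 butanal; 2 formaldehyde (37% aqueous); 3 (E)-crotylboronic acid pinacol ester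
Product: 5 (2S,3S,4S)-2-ethyl-4-methylhex-5-ene-1,3-diol, via hydroxy aldehyde 4 (not isolated)
Conditions: (R)-2-[Ph2C(OSiMe3)]pyrrolidine (10 mol%), pH 7 buffer (KH2PO4/K2HPO4), PhMe, rt; extract, MgSO4; then 3, (S)-TRIP (5 mol%), 4 Å MS, PhMe, −30 °C; H2O
Reagents that add atoms: formaldehyde 2, C=O; (E)-crotylboronic acid pinacol ester 3, C/C=C/CB1OC(C)(C)C(C)(C)O1
Why: Enamine-catalysed α-hydroxymethylation (cross-aldol with formaldehyde on the enamine face away from the CPh2OSiMe3 group) sets C2 as S, and the phosphoric-acid-catalysed crotylboration of 4 (closed chair transition state, Si face chosen by (S)-TRIP, (E)-crotyl geometry) sets C3 and C4 as the 2,3-syn-3,4-anti triad.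

**Step 2**
Reactants: 5 (2S,3S,4S)-2-ethyl-4-methylhex-5-ene-1,3-diol; 6 methyl 2-ethylacrylate
Product: 7 methyl (2E,4S,5S,6S)-2-ethyl-5-hydroxy-6-(hydroxymethyl)-4-methyloct-2-enoate
Conditions: 6 (5 equiv), second-generation Hoveyda–Grubbs catalyst RuCl2(H2IMes)(=CH–C6H4-2-OiPr) (5 mol%), CH2Cl2, 40 °C
Reagents that add atoms: methyl 2-ethylacrylate 6, CCC(=C)C(=O)OC
Why: Olefin cross-metathesis of the monosubstituted alkene of 5 with the 1,1-disubstituted acrylate gives the thermodynamically favoured (E)-trisubstituted enoate and leaves the stereocentres and free hydroxyls untouched.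

**Step 3**
Reactants: 7 methyl (2E,4S,5S,6S)-2-ethyl-5-hydroxy-6-(hydroxymethyl)-4-methyloct-2-enoate; 8 2-(triphenylphosphoranylidene)butanal
Product: 10 methyl (2E,4S,5S,6S,7E)-2,6,8-triethyl-5-hydroxy-4-methyl-9-oxonona-2,7-dienoate, via formyl ester 9 (not isolated)
Conditions: TEMPO (10 mol%), PhI(OAc)2, CH2Cl2, rt; then 8, PhMe, 70 °C
Reagents that add atoms: 2-(triphenylphosphoranylidene)butanal 8, CCC(C=O)=P(c1ccccc1)(c1ccccc1)c1ccccc1
Why: Nitroxyl-catalysed oxidation takes only the primary alcohol, and Wittig olefination of 9 by the stabilised formyl ylide under neutral conditions gives the (E)-enal without epimerising the α-stereocentre.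

**Step 4**
Reactants: 10 methyl (2E,4S,5S,6S,7E)-2,6,8-triethyl-5-hydroxy-4-methyl-9-oxonona-2,7-dienoate; 8 2-(triphenylphosphoranylidene)butanal
Product: 11 methyl (2E,4S,5S,6S,7E,9E)-2,6,8,10-tetraethyl-5-hydroxy-4-methyl-11-oxoundeca-2,7,9-trienoate
Conditions: 8, PhMe, 100 °C
Reagents that add atoms: 2-(triphenylphosphoranylidene)butanal 8, CCC(C=O)=P(c1ccccc1)(c1ccccc1)c1ccccc1
Why: A second Wittig olefination with the same stabilised ylide extends the chain to the (E,E)-dienal, while the enoate and the secondary alcohol are inert to the ylide.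

**Step 5**
Reactants: 11 methyl (2E,4S,5S,6S,7E,9E)-2,6,8,10-tetraethyl-5-hydroxy-4-methyl-11-oxoundeca-2,7,9-trienoate; 12 diethyl benzylphosphonate
Product: 13 methyl (2E,4S,5S,6S,7E,9E,11E)-2,6,8,10-tetraethyl-5-hydroxy-4-methyl-12-phenyldodeca-2,7,9,11-tetraenoate
Conditions: 12, LiN(SiMe3)2 (2.2 equiv), THF, −78 → 0 °C; aq. NH4Cl; kept cold under Ar and used at once
Reagents that add atoms: diethyl benzylphosphonate 12, CCOP(=O)(Cc1ccccc1)OCC
Why: Horner–Wadsworth–Emmons olefination with the benzylphosphonate anion gives the (E)-styryl group, one extra equivalent of base covers the free hydroxyl, and the fast cold addition outruns enolisation.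

**Step 6**
Reactants: 13 methyl (2E,4S,5S,6S,7E,9E,11E)-2,6,8,10-tetraethyl-5-hydroxy-4-methyl-12-phenyldodeca-2,7,9,11-tetraenoate
Product: 16 methyl (1S,2S,3S,3aR,4R,5S,7aR)-1,4,5,7-tetraethyl-2-hydroxy-3-methyl-5-[(E)-2-phenylethenyl]-2,3,3a,4,5,7a-hexahydro-1H-indene-4-carboxylate, via O-silyl tetraene 14 (not isolated), via O-silyl cycloadduct 15 (not isolated)
Conditions: allyl-SiMe3 (1.5 equiv), (S,S)-IDPi (confined imidodiphosphorimidate acid from two 3,3'-diaryl-BINOL units, P=N–SO2CF3 groups; 3 mol%), CH2Cl2, −60 → −20 °C; then K2CO3, MeOH, 0 °C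
Reagents that add atoms: none
Why: Proposed new method: a silylium-ion, chiral-counteranion-catalysed intramolecular Diels–Alder reaction. Protodesilylation of allyl-SiMe3 by the chiral acid gives Me3Si+ paired with the chiral anion, which first caps the C5–OH (14) and then reversibly silylates the ester carbonyl, lowering the LUMO of the α-ethyl enoate. Bonding is asynchronous (C3–C7 leads, the C8–C10 allyl-cation character being stabilised by two ethyl groups and the styryl unit) and ester-endo, through the conformer in which H-4 and H-6 eclipse the neighbouring alkenes (A(1,3) strain). This gives the trans ring fusion and sets C3a (R), C4 (R), C5 (S) and C7a (R), and silyl transfer to the next ester closes the cycle. The closest known reaction type is the silylium/IDPi-catalysed intermolecular Diels–Alder reaction of α,β-unsaturated methyl esters with cyclopentadiene, not yet shown intramolecularly, for an α-branched enoate, or for joining two quaternary carbons.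

**Step 7**
Reactants: 16 methyl (1S,2S,3S,3aR,4R,5S,7aR)-1,4,5,7-tetraethyl-2-hydroxy-3-methyl-5-[(E)-2-phenylethenyl]-2,3,3a,4,5,7a-hexahydro-1H-indene-4-carboxylate
Product: 17 methyl (1S,3S,3aR,4R,5S,7aR)-1,4,5,7-tetraethyl-3-methyl-2-oxo-5-[(E)-2-phenylethenyl]-2,3,3a,4,5,7a-hexahydro-1H-indene-4-carboxylate
Conditions: Dess–Martin periodinane, CH2Cl2, 0 °C → rt
Reagents that add atoms: none
Why: Dess–Martin oxidation of the secondary alcohol; both α-carbons of the new ketone already carry their alkyl groups trans to the neighbouring ring substituents (the more stable arrangement), so no stereocentre is at risk.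

**Step 8**
Reactants: 17 methyl (1S,3S,3aR,4R,5S,7aR)-1,4,5,7-tetraethyl-3-methyl-2-oxo-5-[(E)-2-phenylethenyl]-2,3,3a,4,5,7a-hexahydro-1H-indene-4-carboxylate
Product: 18 (1S,3S,3aR,4R,5S,7aR)-1,4,5,7-tetraethyl-3-methyl-2-oxo-5-[(E)-2-phenylethenyl]-2,3,3a,4,5,7a-hexahydro-1H-indene-4-carboxylic acid
Conditions: LiI (10 equiv), EtOAc, 80 °C; then 1 M HCl
Reagents that add atoms: none
Why: Nucleophilic O-demethylation (SN2 attack of iodide on the methyl group of the lithium-coordinated ester) frees the neopentyl acid without attack at the hindered carbonyl and without base that could epimerise C1/C3 or open the ring by retro-Michael reaction.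

**Compound list**
1 | butanal | CCCC=O | starting material
2 | formaldehyde (37% aqueous) | C=O | starting material
3 | (E)-crotylboronic acid pinacol ester, 2-[(2E)-but-2-en-1-yl]-4,4,5,5-tetramethyl-1,3,2-dioxaborolane | C/C=C/CB1OC(C)(C)C(C)(C)O1 | starting material
4 | (S)-2-(hydroxymethyl)butanal | OC[C@H](CC)C=O | intermediate
5 | (2S,3S,4S)-2-ethyl-4-methylhex-5-ene-1,3-diol | OC[C@H](CC)[C@@H](O)[C@@H](C)C=C | intermediate
6 | methyl 2-ethylacrylate (methyl 2-methylidenebutanoate) | CCC(=C)C(=O)OC | starting material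
7 | methyl (2E,4S,5S,6S)-2-ethyl-5-hydroxy-6-(hydroxymethyl)-4-methyloct-2-enoate | COC(=O)/C(CC)=C/[C@H](C)[C@H](O)[C@@H](CC)CO | intermediate
8 | 2-(triphenylphosphoranylidene)butanal | CCC(C=O)=P(c1ccccc1)(c1ccccc1)c1ccccc1 | starting material
9 | methyl (2E,4S,5S,6R)-2-ethyl-6-formyl-5-hydroxy-4-methyloct-2-enoate | COC(=O)/C(CC)=C/[C@H](C)[C@H](O)[C@@H](CC)C=O | intermediate
10 | methyl (2E,4S,5S,6S,7E)-2,6,8-triethyl-5-hydroxy-4-methyl-9-oxonona-2,7-dienoate | COC(=O)/C(CC)=C/[C@H](C)[C@H](O)[C@@H](CC)/C=C(CC)/C=O | intermediate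
11 | methyl (2E,4S,5S,6S,7E,9E)-2,6,8,10-tetraethyl-5-hydroxy-4-methyl-11-oxoundeca-2,7,9-trienoate | COC(=O)/C(CC)=C/[C@H](C)[C@H](O)[C@@H](CC)/C=C(CC)/C=C(CC)/C=O | intermediate
12 | diethyl benzylphosphonate | CCOP(=O)(Cc1ccccc1)OCC | starting material
13 | methyl (2E,4S,5S,6S,7E,9E,11E)-2,6,8,10-tetraethyl-5-hydroxy-4-methyl-12-phenyldodeca-2,7,9,11-tetraenoate | COC(=O)/C(CC)=C/[C@H](C)[C@H](O)[C@@H](CC)/C=C(CC)/C=C(CC)/C=C/c1ccccc1 | intermediate
14 | methyl (2E,4S,5S,6S,7E,9E,11E)-2,6,8,10-tetraethyl-4-methyl-12-phenyl-5-[(trimethylsilyl)oxy]dodeca-2,7,9,11-tetraenoate | COC(=O)/C(CC)=C/[C@H](C)[C@H](O[Si](C)(C)C)[C@@H](CC)/C=C(CC)/C=C(CC)/C=C/c1ccccc1 | intermediate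
15 | methyl (1S,2S,3S,3aR,4R,5S,7aR)-1,4,5,7-tetraethyl-3-methyl-5-[(E)-2-phenylethenyl]-2-[(trimethylsilyl)oxy]-2,3,3a,4,5,7a-hexahydro-1H-indene-4-carboxylate | CCC1=C[C@@](/C=C/c2ccccc2)(CC)[C@](CC)(C(=O)OC)[C@@H]2[C@@H]1[C@H](CC)[C@@H](O[Si](C)(C)C)[C@H]2C | intermediate
16 | methyl (1S,2S,3S,3aR,4R,5S,7aR)-1,4,5,7-tetraethyl-2-hydroxy-3-methyl-5-[(E)-2-phenylethenyl]-2,3,3a,4,5,7a-hexahydro-1H-indene-4-carboxylate | CCC1=C[C@@](/C=C/c2ccccc2)(CC)[C@](CC)(C(=O)OC)[C@@H]2[C@@H]1[C@H](CC)[C@@H](O)[C@H]2C | intermediate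
17 | methyl (1S,3S,3aR,4R,5S,7aR)-1,4,5,7-tetraethyl-3-methyl-2-oxo-5-[(E)-2-phenylethenyl]-2,3,3a,4,5,7a-hexahydro-1H-indene-4-carboxylate | CCC1=C[C@@](/C=C/c2ccccc2)(CC)[C@](CC)(C(=O)OC)[C@@H]2[C@@H]1[C@H](CC)C(=O)[C@H]2C | intermediate
18 | (1S,3S,3aR,4R,5S,7aR)-1,4,5,7-tetraethyl-3-methyl-2-oxo-5-[(E)-2-phenylethenyl]-2,3,3a,4,5,7a-hexahydro-1H-indene-4-carboxylic acid (CNP0324606.3) | CCC1=C[C@@](/C=C/c2ccccc2)(CC)[C@](CC)(C(=O)O)[C@@H]2[C@@H]1[C@H](CC)C(=O)[C@H]2C | target

**Step count and risks**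
Total steps: 8. Longest linear sequence: 8 (butanal to 18).

Step 6 (the proposed new cycloaddition) is the most likely to fail: the silylium acid may oligomerise the styryl triene, the catalyst antipode may be mismatched with the substrate bias, or turnover may stall. The fallback sets out from 13 and uses only known chemistry. TBSOTf and 2,6-lutidine in CH2Cl2 give methyl (2E,4S,5S,6S,7E,9E,11E)-5-[(tert-butyldimethylsilyl)oxy]-2,6,8,10-tetraethyl-4-methyl-12-phenyldodeca-2,7,9,11-tetraenoate F6. Heating this in toluene at 100 °C with a trace of BHT effects the uncatalysed, substrate-controlled intramolecular Diels–Alder reaction (the biomimetic mode on an O-silylated substrate) to methyl (1S,2S,3S,3aR,4R,5S,7aR)-2-[(tert-butyldimethylsilyl)oxy]-1,4,5,7-tetraethyl-3-methyl-5-[(E)-2-phenylethenyl]-2,3,3a,4,5,7a-hexahydro-1H-indene-4-carboxylate F7. Bu4NF in THF then brings the route back at 16.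

Step 1 is next: aldehyde 4 is water-soluble, dimerises and can dehydrate to 2-ethylacrolein, and its free hydroxyl may erode the catalyst-controlled crotylboration. The fallback sets out from 1 and 2 and replaces the telescoped, protecting-group-free relay by a stop-and-protect sequence. After the same amine-catalysed hydroxymethylation, TBSCl and imidazole are added to the dried organic phase and (S)-2-{[(tert-butyldimethylsilyl)oxy]methyl}butanal F1 is isolated. F1 is crotylated with 3 under (S)-TRIP to (2S,3S,4S)-1-[(tert-butyldimethylsilyl)oxy]-2-ethyl-4-methylhex-5-en-3-ol F2. Bu4NF in THF returns the route at 5.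

Step 2 is third: cross-metathesis to a trisubstituted enoate next to a branched allylic carbon may be slow or give homodimers. The fallback sets out from 5 and builds the enoate by ozonolysis and Wittig olefination instead. 2,2-Dimethoxypropane with pyridinium tosylate gives (4S,5S)-4-[(2S)-but-3-en-2-yl]-5-ethyl-2,2-dimethyl-1,3-dioxane F3. O3 in CH2Cl2 at −78 °C followed by PPh3 gives (2R)-2-[(4R,5S)-5-ethyl-2,2-dimethyl-1,3-dioxan-4-yl]propanal F4. Methyl 2-(triphenylphosphoranylidene)butanoate in CH2Cl2 at 40 °C gives methyl (2E,4S)-2-ethyl-4-[(4S,5S)-5-ethyl-2,2-dimethyl-1,3-dioxan-4-yl]pent-2-enoate F5. Aqueous acetic acid removes the acetonide and returns the route at 7.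

**Further compounds**
F1 | step 1 | (S)-2-{[(tert-butyldimethylsilyl)oxy]methyl}butanal | CC(C)(C)[Si](C)(C)OC[C@H](CC)C=O
F2 | step 1 | (2S,3S,4S)-1-[(tert-butyldimethylsilyl)oxy]-2-ethyl-4-methylhex-5-en-3-ol | CC(C)(C)[Si](C)(C)OC[C@H](CC)[C@@H](O)[C@@H](C)C=C
F3 | step 2 | (4S,5S)-4-[(2S)-but-3-en-2-yl]-5-ethyl-2,2-dimethyl-1,3-dioxane | CC1(C)OC[C@H](CC)[C@H]([C@@H](C)C=C)O1
F4 | step 2 | (2R)-2-[(4R,5S)-5-ethyl-2,2-dimethyl-1,3-dioxan-4-yl]propanal | CC1(C)OC[C@H](CC)[C@H]([C@@H](C)C=O)O1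
F5 | step 2 | methyl (2E,4S)-2-ethyl-4-[(4S,5S)-5-ethyl-2,2-dimethyl-1,3-dioxan-4-yl]pent-2-enoate | COC(=O)/C(CC)=C/[C@H](C)[C@@H]1OC(C)(C)OC[C@@H]1CC
F6 | step 6 | methyl (2E,4S,5S,6S,7E,9E,11E)-5-[(tert-butyldimethylsilyl)oxy]-2,6,8,10-tetraethyl-4-methyl-12-phenyldodeca-2,7,9,11-tetraenoate | COC(=O)/C(CC)=C/[C@H](C)[C@H](O[Si](C)(C)C(C)(C)C)[C@@H](CC)/C=C(CC)/C=C(CC)/C=C/c1ccccc1
F7 | step 6 | methyl (1S,2S,3S,3aR,4R,5S,7aR)-2-[(tert-butyldimethylsilyl)oxy]-1,4,5,7-tetraethyl-3-methyl-5-[(E)-2-phenylethenyl]-2,3,3a,4,5,7a-hexahydro-1H-indene-4-carboxylate | CCC1=C[C@@](/C=C/c2ccccc2)(CC)[C@](CC)(C(=O)OC)[C@@H]2[C@@H]1[C@H](CC)[C@@H](O[Si](C)(C)C(C)(C)C)[C@H]2C
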